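## Structural features

The target is a biflavan: two 2-arylchroman units joined by one C–C bond from C4 of the upper unit to C8 of the lower unit. The upper unit is a 3-deoxyflavan with a 7-hydroxyl on ring A and a 3,4-dihydroxyphenyl ring B; the lower unit is a flavan-3-ol with a 5,7-dihydroxy ring A and a 3,4,5-trihydroxyphenyl ring B. Read from the SMILES string, the upper unit is (2S,4R), with the aryl groups at C2 and C4 trans across the C3 methylene, and the lower unit is (2R,3R), with the adjacent C2 aryl and C3 hydroxyl groups cis. The two pairs of stereocentres lie in different rings, but upper C4 sits on the carbon ortho to lower O1, so it is close to the lower pyran ring. Fragile elements are the eight phenolic hydroxyls (a pyrogallol and a catechol among them, easily oxidised in air and base), the doubly benzylic C4–C8 bond to a phloroglucinol-type ring (it can re-ionise in acid), and the two benzylic ether bonds O1–C2. The real difficulties are the regiochemistry on lower ring A (link at C8 and not at C6), the 2,4-trans relationship in the upper pyran ring, and the 2,3-cis relationship in the lower pyran ring, where a C3 ketone on the way makes C2–H acidic. The key step exploits lower ring C: O1–C8a–C4a–C4 is the O–C–C–CHO array of a salicylaldehyde, and C2–C3 with ring B is the Cβ–Cα pair of a cinnamaldehyde. Forming O1–C2 and C3–C4 therefore closes this ring with C2 as the only stereocentre and leaves a formyl group on C3 as the handle for the C3 oxygen.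

## Logic of the disconnections

20 back to 19: the eight aryl O–CH2Ph bonds are cut. Benzyl is the one protecting group that survives every earlier step and leaves in a single neutral operation, so all polyphenol handling is moved to the last step. The forward hydrogenolysis must spare the two cyclic benzylic C2–O1 bonds and the C4–C8 bond.

19 back to 18: the C3–H bond of the carbinol is cut, going back to the C3 ketone. This separates the 2,3-cis problem from ring construction and reduces the lower unit to one stereocentre. The forward reduction must deliver hydride anti to the C2 aryl group and must be faster than enolisation towards C2.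

18 back to 15, through 17 and 16: the C3–O bond is exchanged for a C3–C bond to a carboxyl group. The C3 oxygen thereby becomes the residue of a one-carbon appendage that the ring-forming step can carry. The forward degradation (acyl azide, isocyanate, hydrolysis) must leave C2 untouched.

15 back to 14: only the oxidation level of the appendage changes, from acid to aldehyde. The forward oxidation must not attack the C3=C4 bond or the electron-rich rings.

14 back to 10 and 13: the lower O1–C2 and C3–C4 bonds are cut (the C3=C4 double bond is the trace of an aldol dehydration). This removes the whole lower pyran ring and ring B in one stroke and leaves a salicylaldehyde and an enal. The forward step must set C2 under catalyst control, and 10 must offer a single free hydroxyl, the one next to the flavanyl-bearing carbon, or the link comes out as 4→6.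

13 back to 11 and 12: the Cα=Cβ bond of the enal is cut. Both pieces are commercial; the forward olefination must stop after one two-carbon homologation and give the E isomer.

10 back to 9: two O–benzyl bonds on the phloroglucinol-derived ring are cut. This is where the three hydroxyls are told apart; the forward etherification must leave the hindered, hydrogen-bonded hydroxyl free.

9 back to 7, through 8: the aryl–CHO bond is cut. The two open ring positions of 7 are equivalent, so the forward formylation has no regiochemical choice and must only stop after one substitution.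

7 back to 5 and 6: the C4–aryl bond (the future C4–C8 link) is cut. The nucleophile is symmetrical, so one constitution is possible; the forward alkylation must add trans to the C2 aryl group and avoid double alkylation.

5 back to 4, then to 2 and 3, then to 1: the C4–H bond, the C2–aryl bond and the 7-O–benzyl bond are cut in turn. The upper ring A is bought ready-made in 1; the forward conjugate arylation must set C2 (S) by catalyst control.

## Other disconnections considered

Alternative 1: The cut removes upper ring A almost entirely (C4a–C5, C6–C7, C7–C8 and C4a–C8a), which also opens upper ring C. The precursor would be the open-chain diazo enone A2, which carries an ethynyl ether on the C2 oxygen and a diazo vinyl ketone on C4, next to the complete benzylated lower unit. Forward, irradiation would trigger a Wolff rearrangement to a vinylketene, intramolecular [2+2] addition across the ynol ether, 4π opening of the cyclobutenone and 6π closure, giving phenol A1 after tautomerisation.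
- In its favour: two rings and the C7 phenol arise in one neutral operation after the acid-sensitive C4–C8 bond already exists. The substitution pattern of upper ring A is fixed by the mechanism. The lower unit enters whole, so its 2,3-cis pair could come from the chiral pool instead of being built; on that point it is better than the chosen plan, which has to pass through an epimerisable C3 ketone.
- Against it here: upper ring A is the least demanding part of the target and is commercially available in 1. The cut leaves the C4–C8 bond and the upper 1,3-related stereocentres to be made on an open chain, without the conformational help that the chosen plan draws from the ring. A2 combines three labile groups (an ethynyl ether of a secondary benzylic alcohol, a diazo ketone, a vinyl ketone) with nine ultraviolet-absorbing benzyl ether rings.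
- Comparison: better on the lower stereocentres; weaker on the upper ones; equal in the final deprotection (one hydrogenolysis, with one benzyl group fewer to remove from A1); clearly longer to the precursor.

Alternative 2: The cut takes apart lower ring A (C7–C8, C8a–C4a, C6–C7) into the siloxyalkyne A4, carried on upper C4, and the cyclobutenone A5, which bears the C5 benzyloxy group and the cinnamyl chain. Forward, heating would open A5 to a vinylketene; [2+2] addition to A4, ring opening and 6π closure would give the pentasubstituted phenol A3.
- In its favour: the polarity of the ketene–ynol ether addition puts the flavanyl carbon next to the new C7 hydroxyl and the silyloxy carbon at C8a. The 4→8 connectivity and three differently protected oxygens are therefore secured by mechanism, with no selective protection; on this point it is better than the chosen plan, which relies on a selective dibenzylation.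
- Against it here: A3 still lacks the lower pyran ring and both lower stereocentres. Silyl removal, enantioselective oxidation of the cinnamyl alkene, cyclisation and a correction to 2,3-cis would follow, which is more work after the key step than the four steps of the chosen plan. A4 needs the same trans-selective bond formation at upper C4 as the chosen plan (equal on that point) plus the construction of an acid- and moisture-sensitive siloxyalkyne. A donor-substituted cyclobutenone such as A5 opens reluctantly, and its own alkene could compete for the ketene.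
- Comparison: stronger on regiochemistry; equal on upper C4; weaker on the lower stereocentres and on step economy.

Alternative 3: The cut is the upper O1–C2 bond, going back to the 1,3,3-triarylpropan-1-ol A7 with a free phenol on the future C8a and an (R)-carbinol. Forward, PPh3/DIAD would activate the carbinol and the phenol would displace it with inversion (6-exo-tet) to give the nona-O-benzyl biflavan A6.
- In its favour: the lower unit would be derived from natural (−)-epigallocatechin A8 and stays intact, so neither lower stereocentre has to be made and no flavan-3-one is needed. The closure is mild and neutral, and A6 is one hydrogenolysis from the target; this end game is shorter than that of the chosen plan. Upper C4 could be set by an asymmetric catalyst on the open chain instead of relying on a kinetic facial preference.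
- Against it here: the carbinol is a 3,4-dialkoxybenzylic alcohol, so the activated intermediate may ionise and inversion may be incomplete. A7 requires C8-selective C–C bond formation on the benzylated nucleus derived from A8 (C6 competes), an acyclic C4 stereocentre, an enantioselective ketone reduction, and a phenol pattern with one hydroxyl free.
- Comparison: better on the lower half; equal on the C8/C6 question (intrinsic reactivity there, protection pattern here); riskier in the mechanism of the stereo-defining closure; probably similar in total step count, with more of the effort in preparing the precursor.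

Key step: step 8

Remarks on the chemistry:
- Assumption: the sense of induction of the two chiral catalysts (pyridine-oxazoline ligand in step 2, prolinol silyl ether in step 8) is taken from the accepted steric models. The antipode of either is equally accessible and would be used if a pilot run on a model substrate showed the opposite sense.
- The planned structures were compared with the target SMILES string atom by atom; constitution and all four configurations, (2S,4R) in the upper unit and (2R,3R) in the lower unit, agree. Three design points carry weight: (a) the 4→8 connectivity rests on which hydroxyl of 9 stays free in step 6, not only on the symmetry of 6; (b) upper C4 is adjacent to the reacting oxygen in step 8, so double stereodifferentiation is allowed for; (c) the hydrolysis that releases ketone 18 is run cold and briefly and 18 is reduced at once, because C2–H of 18 is acidic.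
- Abbreviations used in the steps: Bn = benzyl; UF = (2S,4R)-7-(benzyloxy)-2-[3,4-bis(benzyloxy)phenyl]chroman-4-yl; ArG = 3,4,5-tris(benzyloxy)phenyl.

## Route

Step 1
Reactants: 1 7-hydroxychromone
Product: 2 7-(benzyloxy)chromone
Conditions: BnBr, K2CO3, acetone, reflux
Reagents that add atoms: benzyl bromide, BrCc1ccccc1
Why: Williamson etherification of the acidic 7-hydroxyl (a vinylogous acid); potassium carbonate in acetone should not open the pyranone ring.

Step 2
Reactants: 2 7-(benzyloxy)chromone; 3 [3,4-bis(benzyloxy)phenyl]boronic acid
Product: 4 (2S)-7-(benzyloxy)-2-[3,4-bis(benzyloxy)phenyl]chroman-4-one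
Conditions: Pd(OCOCF3)2 (5 mol %), (R)-4-tert-butyl-2-(pyridin-2-yl)-4,5-dihydrooxazole (6 mol %), NH4PF6 (30 mol %), H2O (5 equiv), ClCH2CH2Cl, 60 °C
Reagents that add atoms: none
Why: Enantioselective conjugate addition of an arylboronic acid to a chromone catalysed by cationic divalent palladium (transmetalation, carbopalladation of C2=C3, protonolysis of the palladium enolate), a known entry to 2-arylchroman-4-ones. The tert-butyl group of the ligand decides the face of C2; the (R)-ligand is chosen for 2S by analogy with additions to cyclic enones.

Step 3
Reactants: 4 (2S)-7-(benzyloxy)-2-[3,4-bis(benzyloxy)phenyl]chroman-4-one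
Product: 5 (2S,4S)-7-(benzyloxy)-2-[3,4-bis(benzyloxy)phenyl]chroman-4-ol (2,4-cis; any C4 epimer is carried along)
Conditions: NaBH4, THF/MeOH, 0 °C
Reagents that add atoms: none
Why: Borohydride reduction of the aryl ketone; axial hydride delivery to the half-chair with an equatorial 2-aryl group should give mainly the 2,4-cis alcohol. The configuration at C4 is immaterial because this centre is ionised in step 4.

Step 4
Reactants: 5 (2S,4S)-7-(benzyloxy)-2-[3,4-bis(benzyloxy)phenyl]chroman-4-ol; 6 phloroglucinol (5 equiv)
Product: 7 2-UF-benzene-1,3,5-triol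
Conditions: BF3·OEt2 (0.3 equiv), THF, −20 → 0 °C
Reagents that add atoms: none
Why: Friedel–Crafts alkylation of a phenol by a benzylic alcohol: the Lewis acid ionises C4–OH to a cation stabilised by O1 and the para 7-benzyloxy group, and the symmetrical triol, whose three ring CH positions are equivalent, captures it at carbon with loss of water, so only one constitution can form. Attack along the pseudoaxial trajectory of the half-chair with the 2-aryl group equatorial should place the new aryl group trans to it (4R); low temperature and sub-stoichiometric acid keep the reaction kinetic, and the excess of 6 suppresses double alkylation.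

Step 5
Reactants: 7 2-UF-benzene-1,3,5-triol
Product: 9 3-UF-2,4,6-trihydroxybenzaldehyde, via aryl iminium chloride 8 (not isolated)
Conditions: POCl3 (1.2 equiv), DMF, EtOAc, 0 °C → rt; then H2O, 50 °C
Reagents that add atoms: N,N-dimethylformamide, CN(C)C=O (formyl carbon; also the CH=NMe2 unit of 8); water, O (formyl oxygen); phosphoryl chloride, O=P(Cl)(Cl)Cl (chloride counter-ion of 8 only)
Why: Vilsmeier–Haack formylation of the most electron-rich ring; the two open positions of the trihydroxyphenyl group are interchanged by rotation about the C4–aryl bond, so a single aldehyde can result, and the iminium group of 8 deactivates the ring against a second substitution until it is hydrolysed.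

Step 6
Reactants: 9 3-UF-2,4,6-trihydroxybenzaldehyde
Product: 10 4,6-bis(benzyloxy)-2-hydroxy-3-UF-benzaldehyde
Conditions: BnBr (2.1 equiv), K2CO3, DMF, rt
Reagents that add atoms: benzyl bromide, BrCc1ccccc1
Why: Selective Williamson etherification: the hydroxyl para to the formyl group is the most acidic and the ortho hydroxyl next to the ring CH is unhindered, whereas the hydroxyl between the formyl group and the flavanyl substituent is held in a six-membered hydrogen bond and shielded on both sides, so it should be the one left free. This step fixes the 4→8 connectivity, because only the hydroxyl left free can become O1 of the lower pyran ring.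

Step 7
Reactants: 11 3,4,5-tris(benzyloxy)benzaldehyde; 12 (triphenylphosphoranylidene)acetaldehyde
Product: 13 (E)-3-ArG-prop-2-enal
Conditions: PhMe, 80 °C
Reagents that add atoms: none
Why: Wittig olefination with a stabilised formyl ylide, which gives the E-enal; keeping the ylide close to one equivalent limits a second homologation to the dienal.

Step 8
Reactants: 10 4,6-bis(benzyloxy)-2-hydroxy-3-UF-benzaldehyde; 13 (E)-3-ArG-prop-2-enal (2 equiv)
Product: 14 (2R)-5,7-bis(benzyloxy)-8-UF-2-ArG-2H-chromene-3-carbaldehyde
Conditions: (S)-2-[diphenyl(trimethylsilyloxy)methyl]pyrrolidine (20 mol %), 2-nitrobenzoic acid (20 mol %), 4 Å MS, PhMe, rt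
Reagents that add atoms: none
Why: The pyrrolidine condenses with enal 13 to an E-configured, s-trans iminium ion; the single free hydroxyl of 10 adds to its β-carbon (oxa-Michael addition, forming lower O1–C2), the resulting enamine attacks the neighbouring formyl carbon through its α-carbon (intramolecular aldol, forming lower C3–C4), and loss of water followed by hydrolysis of the conjugated iminium ion releases 14 and the catalyst. The closest known reaction type is the diarylprolinol silyl ether-catalysed domino oxa-Michael/aldol condensation of salicylaldehydes with cinnamaldehydes to 2-aryl-2H-chromene-3-carbaldehydes. The lower pyran ring is closed in the aldol event, a 6-exo-trig attack of the enamine carbon on the aldehyde carbonyl. Lower C2 is the only new stereocentre and is set in the oxa-Michael step by the catalyst: the CPh2(OSiMe3) group covers one face of the iminium ion, the phenol adds to the open face, and by the usual model the (S)-catalyst leads to 2R. The step needs site selectivity among the oxygens of the phloroglucinol-derived ring, which is secured because 10 has only one free hydroxyl, the one between the formyl carbon and the flavanyl-bearing carbon, so the flavanyl group must end at C8. It also needs face selectivity in the presence of the chiral flavanyl group ortho to the reacting oxygen; the shielding group of the catalyst lies much closer to the β-carbon than this substituent does and is expected to dominate. The acid co-catalyst speeds iminium formation and turnover, the sieves favour the dehydration that makes the sequence irreversible and protects C2 from retro-addition, and one molecule of water is the only by-product.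

Step 9
Reactants: 14 (2R)-5,7-bis(benzyloxy)-8-UF-2-ArG-2H-chromene-3-carbaldehyde
Product: 15 (2R)-5,7-bis(benzyloxy)-8-UF-2-ArG-2H-chromene-3-carboxylic acid
Conditions: NaClO2, NaH2PO4, 2-methylbut-2-ene (excess), t-BuOH/THF/H2O, 0 °C → rt
Reagents that add atoms: sodium chlorite, [Na+].[O-]Cl=O (one oxygen)
Why: Pinnick oxidation: chlorous acid adds to the formyl group and fragments to the carboxylic acid and HOCl, leaving the C3=C4 bond and C2 untouched. The alkene scavenger removes HOCl before it can chlorinate the electron-rich C6 position.

Step 10
Reactants: 15 (2R)-5,7-bis(benzyloxy)-8-UF-2-ArG-2H-chromene-3-carboxylic acid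
Product: 18 (2R)-5,7-bis(benzyloxy)-8-UF-2-ArG-chroman-3-one, via acyl azide 16 (not isolated), via vinyl isocyanate 17 (not isolated)
Conditions: (PhO)2P(O)N3, Et3N, PhMe, rt then 80 °C; then 1 M HCl, THF, 0 °C → rt
Reagents that add atoms: water, O (ketone oxygen of 18); diphenylphosphoryl azide, [N-]=[N+]=NP(=O)(Oc1ccccc1)Oc1ccccc1 (azide nitrogens of 16 and nitrogen of 17; none of its atoms remains in 18)
Why: Curtius rearrangement: the acid is converted into acyl azide 16, which loses N2 with migration of the C3 vinyl carbon to nitrogen to give vinyl isocyanate 17, a known route from 2H-chromene-3-carboxylic acids to chroman-3-ones. Cold dilute acid hydrates 17 to a carbamic acid that decarboxylates to the enamine, whose iminium form is hydrolysed to the C3 ketone. Brief, cold hydrolysis and immediate use of 18 limit enolisation towards C2.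

Step 11
Reactants: 18 (2R)-5,7-bis(benzyloxy)-8-UF-2-ArG-chroman-3-one
Product: 19 (2R,3R)-5,7-bis(benzyloxy)-8-UF-2-ArG-chroman-3-ol
Conditions: LiBH(s-Bu)3, LiBr, THF, −78 °C; then aq NaOH, H2O2, 0 °C
Reagents that add atoms: none
Why: Reduction of a flavan-3-one with a bulky trialkylborohydride, known for benzyl-protected flavan-3-ones: hydride reaches the C3 carbonyl from the face opposite the equatorial C2 aryl group, so the hydroxyl ends cis to the aryl group (3R). At −78 °C reduction should outrun enolisation.

Step 12
Reactants: 19 (2R,3R)-5,7-bis(benzyloxy)-8-UF-2-ArG-chroman-3-ol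
Product: 20 (2R,3R)-8-[(2S,4R)-2-(3,4-dihydroxyphenyl)-7-hydroxychroman-4-yl]-2-(3,4,5-trihydroxyphenyl)chroman-3,5,7-triol
Conditions: H2 (1 atm), Pd(OH)2/C, THF/MeOH, rt; filtration and concentration under argon
Reagents that add atoms: none
Why: Hydrogenolysis of eight aryl benzyl ethers; the cyclic benzylic C2–O1 bonds and the C4–C8 bond are not normally cleaved under these conditions. Work-up without air protects the pyrogallol and catechol units.

## Compound list

1 | 7-hydroxy-4H-chromen-4-one | O=c1ccoc2cc(O)ccc12 | starting material
2 | 7-(benzyloxy)-4H-chromen-4-one | O=c1ccoc2cc(OCc3ccccc3)ccc12 | intermediate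
3 | [3,4-bis(benzyloxy)phenyl]boronic acid | OB(O)c1ccc(OCc2ccccc2)c(OCc2ccccc2)c1 | starting material
4 | (2S)-7-(benzyloxy)-2-[3,4-bis(benzyloxy)phenyl]chroman-4-one | c1ccccc1COc1ccc2c(c1)O[C@H](c1ccc(OCc3ccccc3)c(OCc3ccccc3)c1)CC2=O | intermediate
5 | (2S,4S)-7-(benzyloxy)-2-[3,4-bis(benzyloxy)phenyl]chroman-4-ol | c1ccccc1COc1ccc2c(c1)O[C@H](c1ccc(OCc3ccccc3)c(OCc3ccccc3)c1)C[C@@H]2O | intermediate
6 | benzene-1,3,5-triol (phloroglucinol) | Oc1cc(O)cc(O)c1 | starting material
7 | 2-{(2S,4R)-7-(benzyloxy)-2-[3,4-bis(benzyloxy)phenyl]chroman-4-yl}benzene-1,3,5-triol | c1ccccc1COc1ccc2c(c1)O[C@H](c1ccc(OCc3ccccc3)c(OCc3ccccc3)c1)C[C@H]2c1c(O)cc(O)cc1O | intermediate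
8 | [(3-{(2S,4R)-7-(benzyloxy)-2-[3,4-bis(benzyloxy)phenyl]chroman-4-yl}-2,4,6-trihydroxyphenyl)methylidene]dimethylammonium chloride | c1ccccc1COc1ccc2c(c1)O[C@H](c1ccc(OCc3ccccc3)c(OCc3ccccc3)c1)C[C@H]2c1c(O)cc(O)c(C=[N+](C)C)c1O.[Cl-] | intermediate (not isolated)
9 | 3-{(2S,4R)-7-(benzyloxy)-2-[3,4-bis(benzyloxy)phenyl]chroman-4-yl}-2,4,6-trihydroxybenzaldehyde | c1ccccc1COc1ccc2c(c1)O[C@H](c1ccc(OCc3ccccc3)c(OCc3ccccc3)c1)C[C@H]2c1c(O)cc(O)c(C=O)c1O | intermediate
10 | 4,6-bis(benzyloxy)-3-{(2S,4R)-7-(benzyloxy)-2-[3,4-bis(benzyloxy)phenyl]chroman-4-yl}-2-hydroxybenzaldehyde | c1ccccc1COc1ccc2c(c1)O[C@H](c1ccc(OCc3ccccc3)c(OCc3ccccc3)c1)C[C@H]2c1c(OCc2ccccc2)cc(OCc2ccccc2)c(C=O)c1O | intermediate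
11 | 3,4,5-tris(benzyloxy)benzaldehyde | O=Cc1cc(OCc2ccccc2)c(OCc2ccccc2)c(OCc2ccccc2)c1 | starting material
12 | (triphenylphosphoranylidene)acetaldehyde | O=CC=P(c1ccccc1)(c1ccccc1)c1ccccc1 | starting material
13 | (2E)-3-[3,4,5-tris(benzyloxy)phenyl]prop-2-enal | O=C/C=C/c1cc(OCc2ccccc2)c(OCc2ccccc2)c(OCc2ccccc2)c1 | intermediate
14 | (2R)-5,7-bis(benzyloxy)-8-{(2S,4R)-7-(benzyloxy)-2-[3,4-bis(benzyloxy)phenyl]chroman-4-yl}-2-[3,4,5-tris(benzyloxy)phenyl]-2H-chromene-3-carbaldehyde | c1ccccc1COc1ccc2c(c1)O[C@H](c1ccc(OCc3ccccc3)c(OCc3ccccc3)c1)C[C@H]2c1c(OCc2ccccc2)cc(OCc2ccccc2)c2c1O[C@H](c1cc(OCc3ccccc3)c(OCc3ccccc3)c(OCc3ccccc3)c1)C(C=O)=C2 | intermediate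
15 | (2R)-5,7-bis(benzyloxy)-8-{(2S,4R)-7-(benzyloxy)-2-[3,4-bis(benzyloxy)phenyl]chroman-4-yl}-2-[3,4,5-tris(benzyloxy)phenyl]-2H-chromene-3-carboxylic acid | c1ccccc1COc1ccc2c(c1)O[C@H](c1ccc(OCc3ccccc3)c(OCc3ccccc3)c1)C[C@H]2c1c(OCc2ccccc2)cc(OCc2ccccc2)c2c1O[C@H](c1cc(OCc3ccccc3)c(OCc3ccccc3)c(OCc3ccccc3)c1)C(C(=O)O)=C2 | intermediate
16 | (2R)-5,7-bis(benzyloxy)-8-{(2S,4R)-7-(benzyloxy)-2-[3,4-bis(benzyloxy)phenyl]chroman-4-yl}-2-[3,4,5-tris(benzyloxy)phenyl]-2H-chromene-3-carbonyl azide | c1ccccc1COc1ccc2c(c1)O[C@H](c1ccc(OCc3ccccc3)c(OCc3ccccc3)c1)C[C@H]2c1c(OCc2ccccc2)cc(OCc2ccccc2)c2c1O[C@H](c1cc(OCc3ccccc3)c(OCc3ccccc3)c(OCc3ccccc3)c1)C(C(=O)N=[N+]=[N-])=C2 | intermediate (not isolated)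
17 | (2R)-5,7-bis(benzyloxy)-8-{(2S,4R)-7-(benzyloxy)-2-[3,4-bis(benzyloxy)phenyl]chroman-4-yl}-3-isocyanato-2-[3,4,5-tris(benzyloxy)phenyl]-2H-chromene | c1ccccc1COc1ccc2c(c1)O[C@H](c1ccc(OCc3ccccc3)c(OCc3ccccc3)c1)C[C@H]2c1c(OCc2ccccc2)cc(OCc2ccccc2)c2c1O[C@H](c1cc(OCc3ccccc3)c(OCc3ccccc3)c(OCc3ccccc3)c1)C(N=C=O)=C2 | intermediate (not isolated)
18 | (2R)-5,7-bis(benzyloxy)-8-{(2S,4R)-7-(benzyloxy)-2-[3,4-bis(benzyloxy)phenyl]chroman-4-yl}-2-[3,4,5-tris(benzyloxy)phenyl]chroman-3-one | c1ccccc1COc1ccc2c(c1)O[C@H](c1ccc(OCc3ccccc3)c(OCc3ccccc3)c1)C[C@H]2c1c(OCc2ccccc2)cc(OCc2ccccc2)c2c1O[C@H](c1cc(OCc3ccccc3)c(OCc3ccccc3)c(OCc3ccccc3)c1)C(=O)C2 | intermediate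
19 | (2R,3R)-5,7-bis(benzyloxy)-8-{(2S,4R)-7-(benzyloxy)-2-[3,4-bis(benzyloxy)phenyl]chroman-4-yl}-2-[3,4,5-tris(benzyloxy)phenyl]chroman-3-ol | c1ccccc1COc1ccc2c(c1)O[C@H](c1ccc(OCc3ccccc3)c(OCc3ccccc3)c1)C[C@H]2c1c(OCc2ccccc2)cc(OCc2ccccc2)c2c1O[C@H](c1cc(OCc3ccccc3)c(OCc3ccccc3)c(OCc3ccccc3)c1)[C@H](O)C2 | intermediate
20 | (2R,3R)-8-[(2S,4R)-2-(3,4-dihydroxyphenyl)-7-hydroxychroman-4-yl]-2-(3,4,5-trihydroxyphenyl)chroman-3,5,7-triol | Oc1ccc2c(c1)O[C@H](c1ccc(O)c(O)c1)C[C@H]2c1c(O)cc(O)c2c1O[C@H](c1cc(O)c(O)c(O)c1)[C@H](O)C2 | target

## Step count and least certain steps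

Total step count: 12. Longest linear sequence: 11 steps (steps 1–6 and 8–12, from 1 to 20); the enal branch adds one step (step 7).

**Step 8 (key step).**
- What may go wrong: slow oxa-Michael addition, because the phenol is hydrogen-bonded and flanked by the flavanyl group, and the trialkoxy-substituted iminium ion is a weak electrophile. The formyl group, which receives electron density from two alkoxy groups, would also close the ring slowly. Reversible addition and a competing uncatalysed pathway would then erode face selectivity. A mismatch between the catalyst and the chiral flavanyl group next to the reacting oxygen is a further possibility.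
- Fallback: set out from 10 and 13 and run the annulation under achiral, more forcing conditions known for hindered salicylaldehydes (pyrrolidine with benzoic acid, or K2CO3, in dioxane at 80–100 °C). Stereocontrol is given up; 14 is expected together with its lower-C2 epimer, the (2S)-chromene aldehyde F1. Because the upper unit is chiral the two are diastereomers and would be separated by chromatography or crystallisation. The route is rejoined at 14.

**Step 4.**
- What may go wrong: insufficient preference for trans capture of the C4 cation, and drift of the product by acid-mediated re-ionisation of the new C4–aryl bond if the ionisation needs warmer or longer conditions. Self-alkylation of the flavanol and elimination would accompany this.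
- Fallback: set out from 5 and change the mode of activation from protic ionisation to thiophilic activation. Exchange with phenylmethanethiol (BnSH, catalytic BF3·OEt2, CH2Cl2, −20 °C) should give the (2S)-4-(benzylsulfanyl)flavan F2 as a mixture of C4 epimers. AgBF4 in THF at −78 °C with excess 6, quenched cold with Et3N, would then release the cation irreversibly at low temperature, where pseudoaxial capture is most favoured and the product cannot re-ionise. The route is rejoined at 7.

**Step 6.**
- What may go wrong: loss of site control in the etherification, that is benzylation of the hydroxyl next to the flavanyl group instead of the unhindered ortho hydroxyl, or a third benzylation. Any of this would pass a wrong free hydroxyl to the key step and so change the connectivity.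
- Fallback: set out from 5 and use commercial 3,5-bis(benzyloxy)phenol, in which the free hydroxyl is defined from the start. Friedel–Crafts alkylation (catalytic BF3·OEt2, CH2Cl2, −40 °C) should occur mainly ortho to the hydroxyl and give 3,5-bis(benzyloxy)-2-UF-phenol F3, distinguishable and separable from the para isomer because its hydroxyl is hindered. Magnesium-mediated ortho-formylation (MgCl2, Et3N, paraformaldehyde, MeCN, reflux) can then enter only at the one remaining position next to the hydroxyl. The route is rejoined at 10; steps 4 and 5 are bypassed as well.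

**Step 10.**
- What may go wrong: epimerisation at lower C2 during the hydrolysis, by enamine–imine tautomerisation or acid-catalysed enolisation towards C2, and urea formation from the enamine and unreacted isocyanate.
- Fallback: set out from 14 and avoid the hydrolysis. Decarbonylation with the monovalent rhodium complex RhCl(PPh3)3 (stoichiometric, PhMe, 90 °C) should give the (2S)-5,7-bis(benzyloxy)-8-UF-2-ArG-2H-chromene F4; the C2 descriptor changes only because C3 loses its formyl group. Hydroboration–oxidation (BH3·THF, 0 °C; then NaOH, H2O2) should add boron to C3 anti to the aryl group and give the (2R,3S)-2,3-trans-flavan-3-ol F5. Dess–Martin oxidation (NaHCO3, CH2Cl2, 0 °C → rt) would give the ketone under neutral conditions. The route is rejoined at 18; steps 9 and 10 are replaced.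

## Further compounds

F1 | step 8 | (2S)-5,7-bis(benzyloxy)-8-{(2S,4R)-7-(benzyloxy)-2-[3,4-bis(benzyloxy)phenyl]chroman-4-yl}-2-[3,4,5-tris(benzyloxy)phenyl]-2H-chromene-3-carbaldehyde | c1ccccc1COc1ccc2c(c1)O[C@H](c1ccc(OCc3ccccc3)c(OCc3ccccc3)c1)C[C@H]2c1c(OCc2ccccc2)cc(OCc2ccccc2)c2c1O[C@@H](c1cc(OCc3ccccc3)c(OCc3ccccc3)c(OCc3ccccc3)c1)C(C=O)=C2
F2 | step 4 | (2S)-7-(benzyloxy)-4-(benzylsulfanyl)-2-[3,4-bis(benzyloxy)phenyl]chroman (mixture of C4 epimers) | c1ccccc1COc1ccc2c(c1)O[C@H](c1ccc(OCc3ccccc3)c(OCc3ccccc3)c1)CC2SCc1ccccc1
F3 | step 6 | 3,5-bis(benzyloxy)-2-{(2S,4R)-7-(benzyloxy)-2-[3,4-bis(benzyloxy)phenyl]chroman-4-yl}phenol | c1ccccc1COc1ccc2c(c1)O[C@H](c1ccc(OCc3ccccc3)c(OCc3ccccc3)c1)C[C@H]2c1c(OCc2ccccc2)cc(OCc2ccccc2)cc1O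
F4 | step 10 | (2S)-5,7-bis(benzyloxy)-8-{(2S,4R)-7-(benzyloxy)-2-[3,4-bis(benzyloxy)phenyl]chroman-4-yl}-2-[3,4,5-tris(benzyloxy)phenyl]-2H-chromene | c1ccccc1COc1ccc2c(c1)O[C@H](c1ccc(OCc3ccccc3)c(OCc3ccccc3)c1)C[C@H]2c1c(OCc2ccccc2)cc(OCc2ccccc2)c2c1O[C@H](c1cc(OCc3ccccc3)c(OCc3ccccc3)c(OCc3ccccc3)c1)C=C2
F5 | step 10 | (2R,3S)-5,7-bis(benzyloxy)-8-{(2S,4R)-7-(benzyloxy)-2-[3,4-bis(benzyloxy)phenyl]chroman-4-yl}-2-[3,4,5-tris(benzyloxy)phenyl]chroman-3-ol | c1ccccc1COc1ccc2c(c1)O[C@H](c1ccc(OCc3ccccc3)c(OCc3ccccc3)c1)C[C@H]2c1c(OCc2ccccc2)cc(OCc2ccccc2)c2c1O[C@H](c1cc(OCc3ccccc3)c(OCc3ccccc3)c(OCc3ccccc3)c1)[C@@H](O)C2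
A1 | alternative 1 | octa-O-benzyl biflavan with free upper C7 hydroxyl (3-O-benzyl lower unit) | Oc1ccc2c(c1)O[C@H](c1ccc(OCc3ccccc3)c(OCc3ccccc3)c1)C[C@H]2c1c(OCc2ccccc2)cc(OCc2ccccc2)c2c1O[C@H](c1cc(OCc3ccccc3)c(OCc3ccccc3)c(OCc3ccccc3)c1)[C@H](OCc1ccccc1)C2
A2 | alternative 1 | open-chain diazo vinyl ketone carrying an ethynyl ether on the C2 oxygen and the benzylated lower unit on C4 | C#CO[C@H](c1ccc(OCc2ccccc2)c(OCc2ccccc2)c1)C[C@H](C(=[N+]=[N-])C(=O)C=C)c1c(OCc2ccccc2)cc(OCc2ccccc2)c2c1O[C@H](c1cc(OCc3ccccc3)c(OCc3ccccc3)c(OCc3ccccc3)c1)[C@H](OCc1ccccc1)C2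
A3 | alternative 2 | flavan-4-yl phenol with lower C7 hydroxyl, C8a triisopropylsilyl ether, C5 benzyl ether and C4a (E)-cinnamyl group | c1ccccc1COc1ccc2c(c1)O[C@H](c1ccc(OCc3ccccc3)c(OCc3ccccc3)c1)C[C@H]2c1c(O)cc(OCc2ccccc2)c(C/C=C/c2cc(OCc3ccccc3)c(OCc3ccccc3)c(OCc3ccccc3)c2)c1O[Si](C(C)C)(C(C)C)C(C)C
A4 | alternative 2 | 7-(benzyloxy)-2-[3,4-bis(benzyloxy)phenyl]-4-[(triisopropylsilyloxy)ethynyl]chroman with the target configuration at C2 and C4 | c1ccccc1COc1ccc2c(c1)O[C@H](c1ccc(OCc3ccccc3)c(OCc3ccccc3)c1)C[C@H]2C#CO[Si](C(C)C)(C(C)C)C(C)C
A5 | alternative 2 | 3-(benzyloxy)-2-{(2E)-3-[3,4,5-tris(benzyloxy)phenyl]prop-2-en-1-yl}cyclobut-2-en-1-one | O=C1CC(OCc2ccccc2)=C1C/C=C/c1cc(OCc2ccccc2)c(OCc2ccccc2)c(OCc2ccccc2)c1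
A6 | alternative 3 | nona-O-benzyl biflavan (fully benzylated target) | c1ccccc1COc1ccc2c(c1)O[C@H](c1ccc(OCc3ccccc3)c(OCc3ccccc3)c1)C[C@H]2c1c(OCc2ccccc2)cc(OCc2ccccc2)c2c1O[C@H](c1cc(OCc3ccccc3)c(OCc3ccccc3)c(OCc3ccccc3)c1)[C@H](OCc1ccccc1)C2
A7 | alternative 3 | (1R)-1-[3,4-bis(benzyloxy)phenyl]-3-[4-(benzyloxy)-2-hydroxyphenyl]-3-(benzylated epigallocatechin-8-yl)propan-1-ol with the target configuration at C3 of the chain | c1ccccc1COc1ccc(c(O)c1)[C@@H](C[C@@H](O)c1ccc(OCc2ccccc2)c(OCc2ccccc2)c1)c1c(OCc2ccccc2)cc(OCc2ccccc2)c2c1O[C@H](c1cc(OCc3ccccc3)c(OCc3ccccc3)c(OCc3ccccc3)c1)[C@H](OCc1ccccc1)C2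
A8 | alternative 3 | (−)-epigallocatechin, (2R,3R)-2-(3,4,5-trihydroxyphenyl)chroman-3,5,7-triol | Oc1cc(O)c2c(c1)O[C@H](c1cc(O)c(O)c(O)c1)[C@H](O)C2
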